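The unit to count in here is the half-life of approach to the plateau, not the minute.

all flasks: starting material 0.050 M
- oak: second substrate 0.10 M; enzyme 4.6 µM; run made earlier
- maple: second substrate 0.10 M; enzyme 7.5 µM; run made earlier
- cedar: second substrate 0.10 M; enzyme 8.6 µM; run made earlier
- larch: second substrate 0.17 M; enzyme 10 µM; run made earlier
- south-east: second substrate 0.100 M; enzyme 10 µM; time 40 min
- east: second substrate 0.300 M; enzyme 6.0 µM; time 40 min

| oak: time / min | oak: target / % | maple: time / min | maple: target / % | cedar: time / min | cedar: target / % | larch: time / min | larch: target / % |
|---|---|---|---|---|---|---|---|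
| 5.00 | 51 | 5.00 | 76 | 10.0 | 85 | 3.00 | 68 |
| 15.0 | 86 | 15.0 | 87 | 20.0 | 89 | 8.00 | 84 |
| 25.0 | 88 | 25.0 | 85 | 30.0 | 89 | 15.0 | 87 |
| 40.0 | 87 | 40.0 | 83 | 40.0 | 92 | 40.0 | 90 |

(scatter of a reading: 2 percentage points)

- reactions considered so far: second substrate + enzyme <-> complex B; starting material + enzyme <-> complex A; second substrate + enzyme -> spent catalyst; complex B -> enzyme + second product; complex A <-> enzyme + target

* which of the two ends with the higher amount of target, in percent of the starting material charged ("neither" if they lie within 2 percentage points) (south-east / east / neither)
* target at the end, in percent of the starting material charged, south-east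
* target at the end, in percent of the starting material charged, east

1. The last readings of oak, maple, cedar and larch are 87 %, 83 %, 92 % and 90 %, with enzyme from 4.6 µM to 10 µM, so we read the plateau as an equilibrium between starting material and target (thermodynamic control) and take 88 % for it from oak.

2. Oak stood at 51 % after 5.00 min, so, as far as that one scattered reading tells, its gap to the plateau halves every 4.00 min; this is the approach half-life, which we scale inversely with enzyme.

3. On the fastest rung of our ladder stands south-east at 1.84 min, then east at 3.07 min, longer, and both are estimates that count enzyme and leave second substrate out. Larch, at 0.17 M of second substrate, reads 1.37 min, shorter than the 1.84 min that scaling gives, so that reading shows no slowing, but east's 0.300 M lies beyond it.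

4. The next rung is the enzyme's lifetime, for which we have a floor and no value. Oak was still closing its gap up to 15.0 min, and if the loss goes with second substrate, that floor shrinks to 5.00 min in east, longer than east's half-life but worth just 1.63 half-lives.

5. The top rung is the 40 min window, which holds 21.7 half-lives in south-east and 13.0 in east if the enzyme lasts. We commit to the plateau in both flasks, 88 % each, and to "neither", which for east is our wager that its enzyme outlasts that floor.

6. The forecast differs: it says south-east, with 89 % (85 % to 92 %) for south-east and 83 % (66 % to 91 %) for east, on the ground that “competition plus substrate-driven deactivation could cut the total conversion”.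

The flask gives neither, with 87.7 % in south-east and 87.7 % in east.

    second substrate + enzyme ⇌ complex B (K = 3.20 L mol⁻¹, k = 54000 L mol⁻¹ min⁻¹)
    starting material + enzyme ⇌ complex A (K = 51.0 L mol⁻¹, k = 4.00 × 10⁵ L mol⁻¹ min⁻¹)
    second substrate + enzyme → spent catalyst (k = 0.0850 L mol⁻¹ min⁻¹)
    complex B → enzyme + second product (k = 310 min⁻¹)
    complex A ⇌ enzyme + target (K = 0.140 M, k = 2900 min⁻¹)

The neighbouring flask is east with enzyme cut to 1.5 × 10⁻⁶ M. Oak's 4.00 min, scaled to that enzyme, becomes 12.3 min, so the 40 min hold 3.26 half-lives against the 13.0 of east, leaving 10.4 % of the gap open and giving 78.8 % of target. Simulated, this neighbour holds 77.9 % target at 40.0 min, with 22.1 % of the starting material still unbound and 30.0 % of the catalyst charged as spent catalyst.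

The earlier runs and the new flask are simulated from invented constants.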